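Atoms are numbered N1, C2 (methyl), C3 (ester oxygen) and C6 (chain) in each heterocycle, with a for the imine ring A and b for the piperidine ring B. The oxygen on C3b joins a secondary ring carbon to an acyl chain; removing it leaves a 25-membered 3-acylpiperidine keto lactone whose all-cis C2b/C3b/C6b array is what syn hydrogenation of a cyclic β-enamino ketone delivers, so the diolide can be finished by a retentive oxygen insertion.
Retrosynthetic cuts, in order: C2a=N1a (condensation); O–C3b (oxygen removed, 26 to 25 ring atoms); the C3a–O acyl bond (macrolactone); N1b–C2b and C3b–C4b (amino iodide plus ynone); C3a–C4a (thioester plus alkylzinc); C5–C6 in both halves (allylation of one sulfinyl imine).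
Forward: methyl 9-oxononanoate gives one (R)-amino iodide that is used twice. One portion is joined to a lactate thioester and extended to an ynone (half A); the other is annulated onto that ynone to form ring B. Hydrogenation and macrolactonisation give the 25-membered ring, oxygen insertion gives the 26-membered diolide, and ring A is closed last.
Stereochemistry: C6a and C6b come from the (R)-tert-butanesulfinyl auxiliary; C2b and C3b from hydrogen delivery anti to the C6b chain; the C3b–O centre from migration with retention; C3a from Felkin–Anh reduction next to the lactate-derived C2a silyl ether, whose own centre is oxidised away at the end.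

Key step: step 17

Remark: C2a becomes the sp2 imine carbon, so its configuration along the route is free; the (S) series from methyl (S)-lactate is used because its silyl ether steers the hydride to the C3a face required.

Step 1
Reactants: 1 methyl 9-oxononanoate
Product: 2 methyl (E)-9-{[(R)-tert-butylsulfinyl]imino}nonanoate
Conditions: (R)-t-BuS(O)NH2, CuSO4, CH2Cl2, rt
Reagents that add atoms: (R)-tert-butanesulfinamide, CC(C)(C)[S@@](=O)N
Why: Condensation of the aldehyde with the sulfinamide, with CuSO4 as mild Lewis acid and water scavenger, should give the (E)-N-sulfinyl aldimine without touching the methyl ester (imine formation).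

Step 2
Reactants: 2 methyl (E)-9-{[(R)-tert-butylsulfinyl]imino}nonanoate
Product: 3 methyl (9R)-9-{[(R)-tert-butylsulfinyl]amino}dodec-11-enoate
Conditions: allyl bromide, In powder, THF, 60 °C
Reagents that add atoms: allyl bromide, C=CCBr
Why: In this Barbier-type allylation the allylindium reagent should add through a six-membered chair in which indium is bound to the sulfinyl oxygen and tert-butyl is equatorial, so the (R)-sulfinyl group directs attack to the Si face and sets the (R) amine carbon that becomes C6a and C6b, while the ester is inert to allylindium.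

Step 3
Reactants: 3 methyl (9R)-9-{[(R)-tert-butylsulfinyl]amino}dodec-11-enoate
Product: 5 methyl (9R)-9-[(tert-butoxycarbonyl)amino]dodec-11-enoate, via ammonium chloride 4 (not isolated)
Conditions: HCl (4 M in dioxane), MeOH, 0 °C to rt; evaporate; Boc2O, Et3N, CH2Cl2, rt
Reagents that add atoms: di-tert-butyl dicarbonate, CC(C)(C)OC(=O)OC(=O)OC(C)(C)C
Why: Acid methanolysis of the N–S bond followed by carbamate formation exchanges the auxiliary for Boc without touching the stereocentre, and methanol as co-solvent keeps the ester as its methyl ester (sulfinamide cleavage, Boc protection).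

Step 4
Reactants: 5 methyl (9R)-9-[(tert-butoxycarbonyl)amino]dodec-11-enoate
Product: 7 methyl (9R)-9-[(tert-butoxycarbonyl)amino]-11-hydroxyundecanoate, via aldehyde 6 (not isolated)
Conditions: O3, CH2Cl2/MeOH, −78 °C; then NaBH4, −78 to 0 °C
Reagents that add atoms: ozone, [O-][O+]=O
Why: Ozonolysis with reductive work-up cuts the terminal alkene to the primary alcohol, the elimination-prone β-amino aldehyde being reduced as soon as it is released and the methyl ester being inert to NaBH4 at this temperature.

Step 5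
Reactants: 7 methyl (9R)-9-[(tert-butoxycarbonyl)amino]-11-hydroxyundecanoate
Product: 8 methyl (9R)-9-[(tert-butoxycarbonyl)amino]-11-iodoundecanoate
Conditions: I2, PPh3, imidazole, CH2Cl2, 0 °C to rt
Reagents that add atoms: iodine, II
Why: Appel-type iodination converts the primary alcohol into the iodide under neutral conditions that spare the carbamate and the ester.

Step 6
Reactants: 9 methyl (S)-lactate
Product: 10 methyl (S)-2-[(tert-butyldimethylsilyl)oxy]propanoate
Conditions: TBSCl, imidazole, DMF, rt
Reagents that add atoms: tert-butyldimethylsilyl chloride, CC(C)(C)[Si](C)(C)Cl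
Why: Imidazole-mediated silylation gives the bulky, non-chelating ether at the future C2a that is needed for Felkin–Anh control and for survival in the peracid step.

Step 7
Reactants: 10 methyl (S)-2-[(tert-butyldimethylsilyl)oxy]propanoate
Product: 11 S-ethyl (S)-2-[(tert-butyldimethylsilyl)oxy]propanethioate
Conditions: EtSH, Me3Al, CH2Cl2, 0 °C to rt
Reagents that add atoms: ethanethiol, CCS
Why: The aluminium thiolate formed from Me3Al and EtSH exchanges methoxide for ethanethiolate at the ester carbonyl without enolising the α-silyloxy centre (ester to thioester conversion).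

Step 8
Reactants: 8 methyl (9R)-9-[(tert-butoxycarbonyl)amino]-11-iodoundecanoate; 11 S-ethyl (S)-2-[(tert-butyldimethylsilyl)oxy]propanethioate
Product: 13 methyl (9R,13S)-9-[(tert-butoxycarbonyl)amino]-13-[(tert-butyldimethylsilyl)oxy]-12-oxotetradecanoate, via alkylzinc iodide 12 (not isolated)
Conditions: 8, Zn dust (Me3SiCl, BrCH2CH2Br), DMF, 35 °C; then 11, PdCl2(PPh3)2 (5 mol%), toluene, rt
Reagents that add atoms: none
Why: Zinc insertion into the primary C–I bond gives an alkylzinc iodide that tolerates the carbamate N–H and the ester, and Fukuyama coupling (acyl–sulfur oxidative addition to zerovalent palladium formed from PdCl2(PPh3)2, transmetallation, reductive elimination) forms the C3a–C4a bond as a ketone without over-addition or loss of the C2a configuration.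

Step 9
Reactants: 13 methyl (9R,13S)-9-[(tert-butoxycarbonyl)amino]-13-[(tert-butyldimethylsilyl)oxy]-12-oxotetradecanoate
Product: 14 methyl (9R,12S,13S)-9-[(tert-butoxycarbonyl)amino]-13-[(tert-butyldimethylsilyl)oxy]-12-hydroxytetradecanoate
Conditions: LiBH(s-Bu)3, THF, −78 °C; sat. aq. NH4Cl
Reagents that add atoms: none
Why: In this Felkin–Anh reduction the bulky hydride should attack the C3a carbonyl anti to the C2a–O bond held perpendicular to the carbonyl plane and pass hydrogen, not methyl, which sets C3a as (S) (syn to the silyl ether), while ester and carbamate are inert at −78 °C.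

Step 10
Reactants: 14 methyl (9R,12S,13S)-9-[(tert-butoxycarbonyl)amino]-13-[(tert-butyldimethylsilyl)oxy]-12-hydroxytetradecanoate
Product: 15 (9R,12S,13S)-9-[(tert-butoxycarbonyl)amino]-13-[(tert-butyldimethylsilyl)oxy]-12-hydroxy-N-methoxy-N-methyltetradecanamide
Conditions: MeNH(OMe)·HCl, i-PrMgCl, THF, −20 to 0 °C
Reagents that add atoms: N,O-dimethylhydroxylamine hydrochloride, CNOC.Cl
Why: Aminolysis of the unhindered methyl ester by the magnesium amide of N,O-dimethylhydroxylamine gives the Weinreb amide, with extra i-PrMgCl covering the O–H and N–H protons and the cold magnesium alkoxide not inducing silyl migration.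

Step 11
Reactants: 15 (9R,12S,13S)-9-[(tert-butoxycarbonyl)amino]-13-[(tert-butyldimethylsilyl)oxy]-12-hydroxy-N-methoxy-N-methyltetradecanamide
Product: 16 (12R,15S,16S)-12-[(tert-butoxycarbonyl)amino]-16-[(tert-butyldimethylsilyl)oxy]-15-hydroxyheptadec-2-yn-4-one
Conditions: MeC≡CMgBr, THF, 0 °C; inverse quench into cold aq. NaHSO4
Reagents that add atoms: 1-propynylmagnesium bromide, CC#C[Mg]Br
Why: The alkynyl Grignard reagent adds only once to the Weinreb amide because the chelated tetrahedral adduct persists until the acidic quench, which also protonates the released amine so that it cannot add to the ynone.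

Step 12
Reactants: 8 methyl (9R)-9-[(tert-butoxycarbonyl)amino]-11-iodoundecanoate; 16 (12R,15S,16S)-12-[(tert-butoxycarbonyl)amino]-16-[(tert-butyldimethylsilyl)oxy]-15-hydroxyheptadec-2-yn-4-one
Product: 19 methyl 8-{(2R)-5-[(9R,12S,13S)-9-(Boc-amino)-12-hydroxy-13-(TBS-oxy)tetradecanoyl]-6-methyl-1,2,3,4-tetrahydropyridin-2-yl}octanoate, via ammonium trifluoroacetate 17 (not isolated), via acyclic enaminone 18 (not isolated)
Conditions: 8, CF3CO2H, CH2Cl2, 0 °C to rt; evaporate; then 16, i-Pr2NEt, MeCN, rt then 70 °C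
Reagents that add atoms: none
Why: Once the amine is freed in the presence of the ynone, aza-Michael addition at the methyl-bearing alkyne carbon gives the hydrogen-bonded (Z)-enaminone, whose α-carbon then displaces iodide in a 6-(enolendo)-exo-tet alkylation under mild amine base, closing ring B with the C2b methyl and the C3b acyl chain placed unambiguously by the ynone (enaminone annulation).

Step 13
Reactants: 19 methyl 8-{(2R)-5-[(9R,12S,13S)-9-(Boc-amino)-12-hydroxy-13-(TBS-oxy)tetradecanoyl]-6-methyl-1,2,3,4-tetrahydropyridin-2-yl}octanoate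
Product: 20 methyl 8-{(2R,5S,6S)-5-[(9R,12S,13S)-9-(Boc-amino)-12-hydroxy-13-(TBS-oxy)tetradecanoyl]-6-methylpiperidin-2-yl}octanoate (all-cis)
Conditions: H2 (4 bar), PtO2, AcOH, rt; aq. NaHCO3 work-up
Reagents that add atoms: none
Why: Heterogeneous hydrogenation of the tetrasubstituted vinylogous amide should deliver both hydrogens syn from the face opposite the C6b chain, setting C2b and C3b (2bS,3bS) cis to each other and to C6b, while acetic acid keeps the resulting β-amino ketone protonated against retro-Michael epimerisation and leaves silyl ether, carbamate and ester intact.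

Step 14
Reactants: 20 methyl 8-{(2R,5S,6S)-5-[(9R,12S,13S)-9-(Boc-amino)-12-hydroxy-13-(TBS-oxy)tetradecanoyl]-6-methylpiperidin-2-yl}octanoate
Product: 21 methyl 8-{(2R,5S,6S)-1-Boc-5-[(9R,12S,13S)-9-(Boc-amino)-12-hydroxy-13-(TBS-oxy)tetradecanoyl]-6-methylpiperidin-2-yl}octanoate
Conditions: Boc2O, Et3N, CH2Cl2, rt to 40 °C
Reagents that add atoms: di-tert-butyl dicarbonate, CC(C)(C)OC(=O)OC(=O)OC(C)(C)C
Why: Carbamate formation on the ring B nitrogen blocks N-oxidation and retro-Michael opening in later steps, and without an acyl-transfer catalyst the hindered C3a hydroxyl does not react with Boc2O (Boc protection).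

Step 15
Reactants: 21 methyl 8-{(2R,5S,6S)-1-Boc-5-[(9R,12S,13S)-9-(Boc-amino)-12-hydroxy-13-(TBS-oxy)tetradecanoyl]-6-methylpiperidin-2-yl}octanoate
Product: 22 8-{(2R,5S,6S)-1-Boc-5-[(9R,12S,13S)-9-(Boc-amino)-12-hydroxy-13-(TBS-oxy)tetradecanoyl]-6-methylpiperidin-2-yl}octanoic acid
Conditions: Me3SnOH, ClCH2CH2Cl, 80 °C; 0.1 M aq. HCl wash
Reagents that add atoms: trimethyltin hydroxide, C[Sn](C)(C)O
Why: Me3SnOH cleaves the only ester, an unhindered methyl ester, under near-neutral conditions, so the enolisable C3b centre is not epimerised and the C2a silyl ether does not migrate to the free C3a hydroxyl (ester hydrolysis).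

Step 16
Reactants: 22 8-{(2R,5S,6S)-1-Boc-5-[(9R,12S,13S)-9-(Boc-amino)-12-hydroxy-13-(TBS-oxy)tetradecanoyl]-6-methylpiperidin-2-yl}octanoic acid
Product: 23 25-membered keto lactone (C6b–(CH2)7–CO–O–C3a closed; ring B N-Boc all-cis 2bS,3bS,6bR with the ketone C(=O)(CH2)7C6a on C3b; 6aR NHBoc; 3aS; 2aS OTBS)
Conditions: 2-methyl-6-nitrobenzoic anhydride, DMAP, CH2Cl2 (1 mM, slow addition of 22), rt
Reagents that add atoms: none
Why: In this Shiina macrolactonisation the mixed anhydride is passed on by DMAP to the C3a hydroxyl under high dilution, closing the 25-membered ring by acyl activation with the C3a–O bond, and hence its configuration, untouched.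

Step 17
Reactants: 23 25-membered keto lactone
Product: 24 26-membered diolide (as 23 with oxygen between the former ketone carbon and C3b; 3bS retained; C2a still the TBS ether)
Conditions: (CF3CO)2O, H2O2·urea, Na2HPO4, CH2Cl2, 0 °C to rt
Reagents that add atoms: trifluoroperacetic acid (made in the flask), OOC(=O)C(F)(F)F
Why: The peracid adds to the C3b ketone to give the tetrahedral peroxy adduct (Criegee adduct), and the group antiperiplanar to the O–O bond shifts to oxygen as trifluoroacetate leaves, which is the Baeyer–Villiger oxidation of a secondary-alkyl primary-alkyl ketone. The 26-membered ring is not formed by a cyclisation but by ring enlargement: the 1,2-shift inserts one oxygen into the 25-membered ring between the carbonyl carbon and C3b. No new stereocentre arises; the concerted suprafacial shift carries C3b over with retention, so the carbon-based configuration set by hydrogenation becomes the C3b–O configuration. The step needs C3b to migrate in preference to the chain CH2, which the higher migratory aptitude of the secondary carbon should secure and which the Na2HPO4 buffer supports by suppressing acid-catalysed, less selective pathways. It also needs chemoselectivity: both nitrogens are carbamates and C2a is a silyl ether (an acyloxy ketone there would be oxidised as well), so the ketone is the only site open to the peracid, and the buffer keeps Boc and TBS in place.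

Step 18
Reactants: 24 26-membered diolide with C2a TBS ether
Product: 25 26-membered diolide with free (2aS) hydroxyl
Conditions: HF·pyridine, pyridine, THF, 0 °C to rt
Reagents that add atoms: none
Why: Fluoride-mediated desilylation under buffered acidic conditions frees the C2a hydroxyl without base-induced 1,2-acyl shift from C3a and without loss of Boc.

Step 19
Reactants: 25 26-membered diolide with free (2aS) hydroxyl
Product: 26 26-membered diolide with C2a methyl ketone (acetyl on C3a)
Conditions: Dess–Martin periodinane, NaHCO3, CH2Cl2, 0 °C to rt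
Reagents that add atoms: none
Why: Dess–Martin oxidation converts the secondary carbinol into the methyl ketone under buffered neutral conditions that should not epimerise the adjacent acyloxy-bearing C3a.

Step 20
Reactants: 26 26-membered diolide with C2a methyl ketone
Product: 28 target imine diolide CNP0304114.1, via bis(trifluoroacetate) salt 27 (not isolated)
Conditions: CF3CO2H, CH2Cl2, 0 °C; evaporate; then sat. aq. NaHCO3, CH2Cl2, rt
Reagents that add atoms: none
Why: Acidolysis removes both Boc groups, and on neutralisation the C6a primary amine condenses with the C2a ketone by 6-exo-trig addition and dehydration to the cyclic imine of ring A, the hindered ring B amine having no carbonyl partner within reach (imine condensation).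

Compound list
1 | methyl 9-oxononanoate | O=CCCCCCCCC(=O)OC | starting material
2 | methyl (E)-9-{[(R)-tert-butylsulfinyl]imino}nonanoate | CC(C)(C)[S@@](=O)/N=C/CCCCCCCC(=O)OC | intermediate
3 | methyl (9R)-9-{[(R)-tert-butylsulfinyl]amino}dodec-11-enoate | CC(C)(C)[S@@](=O)N[C@@H](CC=C)CCCCCCCC(=O)OC | intermediate
4 | methyl (9R)-9-aminododec-11-enoate hydrochloride (not isolated) | [Cl-].[NH3+][C@@H](CC=C)CCCCCCCC(=O)OC | intermediate
5 | methyl (9R)-9-[(tert-butoxycarbonyl)amino]dodec-11-enoate | CC(C)(C)OC(=O)N[C@@H](CC=C)CCCCCCCC(=O)OC | intermediate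
6 | methyl (9R)-9-[(tert-butoxycarbonyl)amino]-11-oxoundecanoate (not isolated) | CC(C)(C)OC(=O)N[C@@H](CC=O)CCCCCCCC(=O)OC | intermediate
7 | methyl (9R)-9-[(tert-butoxycarbonyl)amino]-11-hydroxyundecanoate | CC(C)(C)OC(=O)N[C@@H](CCO)CCCCCCCC(=O)OC | intermediate
8 | methyl (9R)-9-[(tert-butoxycarbonyl)amino]-11-iodoundecanoate | CC(C)(C)OC(=O)N[C@@H](CCI)CCCCCCCC(=O)OC | intermediate
9 | methyl (S)-lactate | C[C@H](O)C(=O)OC | starting material
10 | methyl (S)-2-[(tert-butyldimethylsilyl)oxy]propanoate | C[C@H](O[Si](C)(C)C(C)(C)C)C(=O)OC | intermediate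
11 | S-ethyl (S)-2-[(tert-butyldimethylsilyl)oxy]propanethioate | C[C@H](O[Si](C)(C)C(C)(C)C)C(=O)SCC | intermediate
12 | {(3R)-3-[(tert-butoxycarbonyl)amino]-11-methoxy-11-oxoundecyl}zinc iodide (not isolated) | CC(C)(C)OC(=O)N[C@@H](CC[Zn]I)CCCCCCCC(=O)OC | intermediate
13 | methyl (9R,13S)-9-[(tert-butoxycarbonyl)amino]-13-[(tert-butyldimethylsilyl)oxy]-12-oxotetradecanoate | C[C@H](O[Si](C)(C)C(C)(C)C)C(=O)CC[C@H](NC(=O)OC(C)(C)C)CCCCCCCC(=O)OC | intermediate
14 | methyl (9R,12S,13S)-9-[(tert-butoxycarbonyl)amino]-13-[(tert-butyldimethylsilyl)oxy]-12-hydroxytetradecanoate | C[C@H](O[Si](C)(C)C(C)(C)C)[C@@H](O)CC[C@H](NC(=O)OC(C)(C)C)CCCCCCCC(=O)OC | intermediate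
15 | (9R,12S,13S)-9-[(tert-butoxycarbonyl)amino]-13-[(tert-butyldimethylsilyl)oxy]-12-hydroxy-N-methoxy-N-methyltetradecanamide | C[C@H](O[Si](C)(C)C(C)(C)C)[C@@H](O)CC[C@H](NC(=O)OC(C)(C)C)CCCCCCCC(=O)N(C)OC | intermediate
16 | (12R,15S,16S)-12-[(tert-butoxycarbonyl)amino]-16-[(tert-butyldimethylsilyl)oxy]-15-hydroxyheptadec-2-yn-4-one | C[C@H](O[Si](C)(C)C(C)(C)C)[C@@H](O)CC[C@H](NC(=O)OC(C)(C)C)CCCCCCCC(=O)C#CC | intermediate
17 | methyl (9R)-9-amino-11-iodoundecanoate trifluoroacetate salt (not isolated) | [O-]C(=O)C(F)(F)F.[NH3+][C@@H](CCI)CCCCCCCC(=O)OC | intermediate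
18 | acyclic (Z)-enaminone: amine of 17 added to the methyl-bearing alkyne carbon of 16 (not isolated) | C[C@H](O[Si](C)(C)C(C)(C)C)[C@@H](O)CC[C@H](NC(=O)OC(C)(C)C)CCCCCCCC(=O)/C=C(/C)N[C@@H](CCI)CCCCCCCC(=O)OC | intermediate
19 | methyl 8-{(2R)-5-[(9R,12S,13S)-9-(Boc-amino)-12-hydroxy-13-(TBS-oxy)tetradecanoyl]-6-methyl-1,2,3,4-tetrahydropyridin-2-yl}octanoate | C[C@H](O[Si](C)(C)C(C)(C)C)[C@@H](O)CC[C@H](NC(=O)OC(C)(C)C)CCCCCCCC(=O)C1=C(C)N[C@H](CCCCCCCC(=O)OC)CC1 | intermediate
20 | methyl 8-{(2R,5S,6S)-5-[(9R,12S,13S)-9-(Boc-amino)-12-hydroxy-13-(TBS-oxy)tetradecanoyl]-6-methylpiperidin-2-yl}octanoate (all-cis) | C[C@H](O[Si](C)(C)C(C)(C)C)[C@@H](O)CC[C@H](NC(=O)OC(C)(C)C)CCCCCCCC(=O)[C@H]1CC[C@@H](CCCCCCCC(=O)OC)N[C@H]1C | intermediate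
21 | N-Boc derivative of 20 | C[C@H](O[Si](C)(C)C(C)(C)C)[C@@H](O)CC[C@H](NC(=O)OC(C)(C)C)CCCCCCCC(=O)[C@H]1CC[C@@H](CCCCCCCC(=O)OC)N(C(=O)OC(C)(C)C)[C@H]1C | intermediate
22 | seco acid: carboxylic acid of 21 | C[C@H](O[Si](C)(C)C(C)(C)C)[C@@H](O)CC[C@H](NC(=O)OC(C)(C)C)CCCCCCCC(=O)[C@H]1CC[C@@H](CCCCCCCC(=O)O)N(C(=O)OC(C)(C)C)[C@H]1C | intermediate
23 | 25-membered keto lactone (ketone on C3b; 2bS,3bS,6bR,6aR,3aS,2aS; N-Boc, NHBoc, C2a OTBS) | O1[C@H]([C@H](C)O[Si](C)(C)C(C)(C)C)CC[C@H](NC(=O)OC(C)(C)C)CCCCCCCC(=O)[C@H]2CC[C@@H](CCCCCCCC1=O)N(C(=O)OC(C)(C)C)[C@H]2C | intermediate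
24 | 26-membered diolide with C2a TBS ether (C3b–O–C(=O); 3bS) | O1[C@H]([C@H](C)O[Si](C)(C)C(C)(C)C)CC[C@H](NC(=O)OC(C)(C)C)CCCCCCCC(=O)O[C@H]2CC[C@@H](CCCCCCCC1=O)N(C(=O)OC(C)(C)C)[C@H]2C | intermediate
25 | 26-membered diolide with free (2aS) hydroxyl | O1[C@H]([C@H](C)O)CC[C@H](NC(=O)OC(C)(C)C)CCCCCCCC(=O)O[C@H]2CC[C@@H](CCCCCCCC1=O)N(C(=O)OC(C)(C)C)[C@H]2C | intermediate
26 | 26-membered diolide with C2a methyl ketone | O1[C@H](C(C)=O)CC[C@H](NC(=O)OC(C)(C)C)CCCCCCCC(=O)O[C@H]2CC[C@@H](CCCCCCCC1=O)N(C(=O)OC(C)(C)C)[C@H]2C | intermediate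
27 | diamino ketone diolide as its bis(trifluoroacetate) salt (not isolated) | O1[C@H](C(C)=O)CC[C@H]([NH3+])CCCCCCCC(=O)O[C@H]2CC[C@@H](CCCCCCCC1=O)[NH2+][C@H]2C.[O-]C(=O)C(F)(F)F.[O-]C(=O)C(F)(F)F | intermediate
28 | CNP0304114.1: 26-membered diolide with ring A as the 2-methyl cyclic imine (3aS,6aR) and ring B as the all-cis piperidine (2bS,3bS,6bR) | CC1=N[C@@H]2CCCCCCCC(=O)O[C@H]3CC[C@@H](CCCCCCCC(=O)O[C@H]1CC2)N[C@H]3C | target

Total step count: 20.
Longest linear sequence: 18 steps (steps 1–5 and 8–20); the lactate branch (steps 6–7) joins at step 8, and iodide 8 is used in both step 8 and step 12.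

Steps most likely to fail

Step 17. The chain CH2 may migrate in competition with C3b, or peracid addition to the ketone inside the macrocycle may be slow enough for carbamate cleavage to overtake it. The fallback inserts the oxygen on a methyl ketone, where only the ring carbon competes with methyl, and then forms both ester bonds by acylation; it sets out from 8 and 14 and returns at 24. Salt 17 (from 8 as in step 12) and pent-3-yn-2-one with i-Pr2NEt in MeCN give the acyclic acetyl enaminone F1, which closes on warming to the 3-acetyl tetrahydropyridine F2. H2 over PtO2 in AcOH gives the all-cis 3-acetylpiperidine F3, Boc2O the carbamate F4, CF3CO3H with Na2HPO4 the acetate F5, and K2CO3 in MeOH the piperidinol F6. In parallel 14 is converted with Et3SiCl and imidazole into the triethylsilyl ether F7 and with Me3SnOH into the acid F8. Yamaguchi esterification of F6 with F8 (2,4,6-trichlorobenzoyl chloride, Et3N, DMAP) gives the diester F9. Pyridinium p-toluenesulfonate in MeOH removes the triethylsilyl group to give the hydroxy ester F10, Me3SnOH gives the seco acid F11, and the conditions of step 16 close the C3a–O bond to 24.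

Step 12. The liberated amino iodide may alkylate itself (azetidine or oligomer) before it adds to the ynone, or the enaminone may be alkylated away from its α-carbon. The fallback separates conjugate addition from ring closure; it sets out from 7 and 16 and returns at 19. HCl in dioxane converts 7 into the amino alcohol hydrochloride F12, which with 16 and i-Pr2NEt in MeCN gives the hydroxy enaminone F13 with no electrophile present. Selective sulfonylation of the primary hydroxyl (MsCl, Et3N, CH2Cl2, −20 °C) gives the mesylate F14, and NaI with i-Pr2NEt in warm MeCN closes ring B to 19.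

Step 13. Hydrogen may be delivered to the wrong face, reduction may continue past the ketone to the carbinol, or the free β-amino ketone may epimerise by retro-Michael opening. The fallback hydrogenates an N-acylated enaminone after ring closure; it sets out from 19 and returns at 23. Me3SnOH converts 19 into the enaminone seco acid F15, and the conditions of step 16 give the 25-membered enaminone lactone F16, which has no enolisable stereocentre and an unreactive vinylogous amide nitrogen. With no hydroxyl left, Boc2O and DMAP give the N-Boc enaminone F17, an electron-poor alkene whose C6b substituent is forced axial. H2 over Pd/C, which does not reduce aliphatic ketones, should then add anti to that substituent and give 23 directly.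

Further compounds
F1 | step 17 | methyl (9R)-11-iodo-9-{[(Z)-4-oxopent-2-en-2-yl]amino}undecanoate | CC(=O)/C=C(/C)N[C@@H](CCI)CCCCCCCC(=O)OC
F2 | step 17 | methyl 8-[(2R)-5-acetyl-6-methyl-1,2,3,4-tetrahydropyridin-2-yl]octanoate | CC(=O)C1=C(C)N[C@H](CCCCCCCC(=O)OC)CC1
F3 | step 17 | methyl 8-[(2R,5S,6S)-5-acetyl-6-methylpiperidin-2-yl]octanoate (all-cis) | CC(=O)[C@H]1CC[C@@H](CCCCCCCC(=O)OC)N[C@H]1C
F4 | step 17 | tert-butyl (2S,3S,6R)-3-acetyl-6-(8-methoxy-8-oxooctyl)-2-methylpiperidine-1-carboxylate | CC(=O)[C@H]1CC[C@@H](CCCCCCCC(=O)OC)N(C(=O)OC(C)(C)C)[C@H]1C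
F5 | step 17 | tert-butyl (2S,3S,6R)-3-acetoxy-6-(8-methoxy-8-oxooctyl)-2-methylpiperidine-1-carboxylate | CC(=O)O[C@H]1CC[C@@H](CCCCCCCC(=O)OC)N(C(=O)OC(C)(C)C)[C@H]1C
F6 | step 17 | tert-butyl (2S,3S,6R)-3-hydroxy-6-(8-methoxy-8-oxooctyl)-2-methylpiperidine-1-carboxylate | O[C@H]1CC[C@@H](CCCCCCCC(=O)OC)N(C(=O)OC(C)(C)C)[C@H]1C
F7 | step 17 | 12-O-triethylsilyl ether of 14 | C[C@H](O[Si](C)(C)C(C)(C)C)[C@@H](O[Si](CC)(CC)CC)CC[C@H](NC(=O)OC(C)(C)C)CCCCCCCC(=O)OC
F8 | step 17 | carboxylic acid of F7 | C[C@H](O[Si](C)(C)C(C)(C)C)[C@@H](O[Si](CC)(CC)CC)CC[C@H](NC(=O)OC(C)(C)C)CCCCCCCC(=O)O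
F9 | step 17 | diester: F8 acylating the C3b hydroxyl of F6 | C[C@H](O[Si](C)(C)C(C)(C)C)[C@@H](O[Si](CC)(CC)CC)CC[C@H](NC(=O)OC(C)(C)C)CCCCCCCC(=O)O[C@H]1CC[C@@H](CCCCCCCC(=O)OC)N(C(=O)OC(C)(C)C)[C@H]1C
F10 | step 17 | hydroxy ester: F9 with free C3a hydroxyl | C[C@H](O[Si](C)(C)C(C)(C)C)[C@@H](O)CC[C@H](NC(=O)OC(C)(C)C)CCCCCCCC(=O)O[C@H]1CC[C@@H](CCCCCCCC(=O)OC)N(C(=O)OC(C)(C)C)[C@H]1C
F11 | step 17 | seco acid: F10 with the C6b chain as carboxylic acid | C[C@H](O[Si](C)(C)C(C)(C)C)[C@@H](O)CC[C@H](NC(=O)OC(C)(C)C)CCCCCCCC(=O)O[C@H]1CC[C@@H](CCCCCCCC(=O)O)N(C(=O)OC(C)(C)C)[C@H]1C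
F12 | step 12 | methyl (9R)-9-amino-11-hydroxyundecanoate hydrochloride | [Cl-].[NH3+][C@@H](CCO)CCCCCCCC(=O)OC
F13 | step 12 | hydroxy (Z)-enaminone: amine of F12 added to ynone 16 | C[C@H](O[Si](C)(C)C(C)(C)C)[C@@H](O)CC[C@H](NC(=O)OC(C)(C)C)CCCCCCCC(=O)/C=C(/C)N[C@@H](CCO)CCCCCCCC(=O)OC
F14 | step 12 | primary mesylate of F13 | C[C@H](O[Si](C)(C)C(C)(C)C)[C@@H](O)CC[C@H](NC(=O)OC(C)(C)C)CCCCCCCC(=O)/C=C(/C)N[C@@H](CCOS(C)(=O)=O)CCCCCCCC(=O)OC
F15 | step 13 | enaminone seco acid: carboxylic acid of 19 | C[C@H](O[Si](C)(C)C(C)(C)C)[C@@H](O)CC[C@H](NC(=O)OC(C)(C)C)CCCCCCCC(=O)C1=C(C)N[C@H](CCCCCCCC(=O)O)CC1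
F16 | step 13 | 25-membered enaminone lactone (C3a–O acyl bond closed; ring B as the N–H tetrahydropyridine) | O1[C@H]([C@H](C)O[Si](C)(C)C(C)(C)C)CC[C@H](NC(=O)OC(C)(C)C)CCCCCCCC(=O)C2=C(C)N[C@H](CCCCCCCC1=O)CC2
F17 | step 13 | N-Boc derivative of F16 at the ring B nitrogen | O1[C@H]([C@H](C)O[Si](C)(C)C(C)(C)C)CC[C@H](NC(=O)OC(C)(C)C)CCCCCCCC(=O)C2=C(C)N(C(=O)OC(C)(C)C)[C@H](CCCCCCCC1=O)CC2
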